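**Retrosynthetic overview**
1. Target ⇒ methylene bridge made last: chiral acylfilicinic acid + 2,6-dihydroxy-4-methoxybutyrophenone + one CH2 from an iminium salt.
2. Acylfilicinic acid ⇒ nonane-2,4-dione (C1 and C3 as nucleophiles) + (R)-methyl hydrogen 2-methyl-2-prenylmalonate (two differentiated acyl carbons): chain acylation, then Claisen ring closure.
3. Half ester ⇒ enantioselective methanolysis (ester C–O bond) of prochiral 5-methyl-5-prenyl Meldrum's acid; this sets the only stereocenter.
4. Meldrum's compound ⇒ methyl Meldrum's acid + prenyl bromide; aryl ketone ⇒ 4-O-methylation of 2,4,6-trihydroxybutyrophenone.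
5. Ring order: the only ring made is the cyclohexanetrione (step 3); the benzene ring and the dioxanedione (opened in step 2) are bought.

Assumption: the catalyst pseudo-enantiomer used in step 2 is taken to be the one that delivers methanol to the carbonyl that gives (R)-4. Descriptors refer to the tautomers drawn.

**Step 1**
Reactants: 1 2,2,5-trimethyl-1,3-dioxane-4,6-dione (methyl Meldrum's acid); 2 1-bromo-3-methylbut-2-ene (prenyl bromide)
Product: 3 2,2,5-trimethyl-5-(3-methylbut-2-en-1-yl)-1,3-dioxane-4,6-dione
Conditions: K2CO3 (1.5 equiv), DMF, 0 °C → rt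
Reagents that add atoms: none
Why: Malonate-type C-alkylation (SN2 at the primary allylic bromide) of the stabilised Meldrum's acid enolate; the product is achiral but prochiral, with its two ring carbonyls enantiotopic.

**Step 2**
Reactants: 3 2,2,5-trimethyl-5-(3-methylbut-2-en-1-yl)-1,3-dioxane-4,6-dione
Product: 4 (R)-2-(methoxycarbonyl)-2,5-dimethylhex-4-enoic acid
Conditions: MeOH (10 equiv), 3,5-bis(trifluoromethyl)phenyl squaramide of either 9-amino-9-deoxy-epi-quinidine or 9-amino-9-deoxy-epi-quinine (10 mol %, pseudo-enantiomer giving (R)-4), MTBE, −20 °C; acid/base extraction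
Reagents that add atoms: methanol, CO
Why: Proposed new method: desymmetrising methanolysis of a prochiral 5,5-disubstituted Meldrum's acid by a bifunctional cinchona squaramide, in which the quinuclidine nitrogen acts as general base for MeOH while the squaramide N–H pair binds the acylal carbonyl under attack, the catalyst docks on the less hindered methyl face of the boat-shaped ring and so delivers methanol to one of the two enantiotopic C=O groups, and irreversible collapse with loss of acetone gives the half ester and sets the quaternary stereocenter in the C–O bond-forming event; the closest known reaction type is the cinchona-catalysed desymmetrising alcoholysis of meso and prochiral cyclic anhydrides (together with the uncatalysed thermal alcoholysis of Meldrum's acids to malonic half esters).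

**Step 3**
Reactants: 4 (R)-2-(methoxycarbonyl)-2,5-dimethylhex-4-enoic acid; 5 nonane-2,4-dione
Product: 8 (R)-2-hexanoyl-3,5-dihydroxy-4-methyl-4-(3-methylbut-2-en-1-yl)cyclohexa-2,5-dien-1-one, via acyl imidazole 6 (not isolated), via triketo ester 7 (not isolated)
Conditions: (i) CDI (1.1 equiv), THF, rt; (ii) add to 5 (2.2 equiv)/LDA (4.4 equiv), THF, −78 → 0 °C; (iii) rt → 45 °C; 1 M HCl, 0 °C
Reagents that add atoms: none
Why: The acyl imidazole is far more electrophilic than the neopentyl-type methyl ester, so the dilithio dianion of 5 is acylated at its terminal CH3 carbon (β-diketone dianion γ-acylation), and the resulting 1,3,5-triketone dianion then closes the ring by Claisen (Dieckmann-type, phloroglucinol-mode) attack of its C6 on the non-enolisable ester, the only six-membered C-cyclisation open to it; no bond at the quaternary carbon is touched, and because the acid carbon becomes C5 and the ester carbon C3 the (R) configuration is carried through.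

**Step 4**
Reactants: 9 1-(2,4,6-trihydroxyphenyl)butan-1-one
Product: 10 1-(2,6-dihydroxy-4-methoxyphenyl)butan-1-one
Conditions: Me2SO4 (1.0 equiv), K2CO3 (1.1 equiv), acetone, reflux
Reagents that add atoms: dimethyl sulfate, COS(=O)(=O)OC
Why: Williamson-type O-methylation that is selective for the para hydroxyl, which is the most acidic and the only one not hydrogen-bonded to the ketone.

**Step 5**
Reactants: 8 (R)-2-hexanoyl-3,5-dihydroxy-4-methyl-4-(3-methylbut-2-en-1-yl)cyclohexa-2,5-dien-1-one; 10 1-(2,6-dihydroxy-4-methoxyphenyl)butan-1-one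
Product: 13 (R)-2-[(3-butanoyl-2,4-dihydroxy-6-methoxyphenyl)methyl]-6-hexanoyl-3,5-dihydroxy-4-methyl-4-(3-methylbut-2-en-1-yl)cyclohexa-2,5-dien-1-one, via Mannich base 11 (not isolated), via methylene trione 12 (not isolated)
Conditions: (i) CH2=NMe2+ I− (1.05 equiv), NaHCO3 (1.1 equiv), CH2Cl2, 0 °C → rt; (ii) 10 (2.5 equiv), MeCN, 60 °C
Reagents that add atoms: N,N-dimethylmethyleneiminium iodide (Eschenmoser's salt), C=[N+](C)C.[I-]
Why: Mannich reaction at the only free ring CH of 8, then thermal loss of dimethylamine gives the quinone-methide-like methylene trione, which is trapped by C3 of the electron-rich phloroglucinol 10 (Michael addition/Friedel–Crafts-type alkylation with rearomatisation); the buffer keeps HI away from the prenyl group and the stereocenter is not involved.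

**Compound list**
1 | 2,2,5-trimethyl-1,3-dioxane-4,6-dione | CC1C(=O)OC(C)(C)OC1=O | starting material
2 | 1-bromo-3-methylbut-2-ene | CC(C)=CCBr | starting material
3 | 2,2,5-trimethyl-5-(3-methylbut-2-en-1-yl)-1,3-dioxane-4,6-dione | CC(C)=CCC1(C)C(=O)OC(C)(C)OC1=O | intermediate
4 | (R)-2-(methoxycarbonyl)-2,5-dimethylhex-4-enoic acid | COC(=O)[C@](C)(CC=C(C)C)C(=O)O | intermediate
5 | nonane-2,4-dione | CCCCCC(=O)CC(C)=O | starting material
6 | methyl (R)-2-(1H-imidazole-1-carbonyl)-2,5-dimethylhex-4-enoate (not isolated) | COC(=O)[C@](C)(CC=C(C)C)C(=O)n1ccnc1 | intermediate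
7 | methyl (R)-2-methyl-2-(3-methylbut-2-en-1-yl)-3,5,7-trioxododecanoate (not isolated) | COC(=O)[C@](C)(CC=C(C)C)C(=O)CC(=O)CC(=O)CCCCC | intermediate
8 | (R)-2-hexanoyl-3,5-dihydroxy-4-methyl-4-(3-methylbut-2-en-1-yl)cyclohexa-2,5-dien-1-one | CCCCCC(=O)C1=C(O)[C@](C)(CC=C(C)C)C(O)=CC1=O | intermediate
9 | 1-(2,4,6-trihydroxyphenyl)butan-1-one | CCCC(=O)c1c(O)cc(O)cc1O | starting material
10 | 1-(2,6-dihydroxy-4-methoxyphenyl)butan-1-one | CCCC(=O)c1c(O)cc(OC)cc1O | intermediate
11 | (R)-2-[(dimethylamino)methyl]-6-hexanoyl-3,5-dihydroxy-4-methyl-4-(3-methylbut-2-en-1-yl)cyclohexa-2,5-dien-1-one (not isolated) | CCCCCC(=O)C1=C(O)[C@](C)(CC=C(C)C)C(O)=C(CN(C)C)C1=O | intermediate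
12 | (S)-2-hexanoyl-3-hydroxy-4-methyl-6-methylidene-4-(3-methylbut-2-en-1-yl)cyclohex-2-ene-1,5-dione (not isolated; descriptor changes by CIP only) | CCCCCC(=O)C1=C(O)[C@](C)(CC=C(C)C)C(=O)C(=C)C1=O | intermediate
13 | (R)-2-[(3-butanoyl-2,4-dihydroxy-6-methoxyphenyl)methyl]-6-hexanoyl-3,5-dihydroxy-4-methyl-4-(3-methylbut-2-en-1-yl)cyclohexa-2,5-dien-1-one | CCCCCC(=O)C1=C(O)[C@](C)(CC=C(C)C)C(O)=C(Cc2c(OC)cc(O)c(C(=O)CCC)c2O)C1=O | target

**Totals**
Total steps: 5. Longest linear sequence: 4 (steps 1 → 2 → 3 → 5).

**Steps most likely to fail**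

Step 2 (the proposed new step). The catalyst has to tell methyl from prenyl at one carbon, and dialkyl Meldrum's acids are less electrophilic than anhydrides, so rate and ee are both uncertain. The fallback uses known chemistry and sets out from 3. Uncatalysed methanolysis in refluxing MeOH gives the racemic half ester 2-(methoxycarbonyl)-2,5-dimethylhex-4-enoic acid F1. Classical resolution by fractional crystallisation gives the 1-phenylethylammonium salt of the (R)-acid F2 (the amine antipode is chosen by which salt is less soluble). Acidification with 1 M HCl comes back to the route at 4. The antipodal acid left in the mother liquor is the half ester that the step-3 fallback needs.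

Step 3. The triketone dianion may O-cyclise to a pyrandione, or the Claisen closure onto the hindered ester may stall. The fallback reverses the order of the two C–C bonds; it sets out from 3 and comes back at 8. Methanolysis with the opposite catalyst pseudo-enantiomer to the one chosen for step 2 (or recovery from the resolution mother liquor) gives the antipodal (S)-half ester F3. 1-Chloro-N,N,2-trimethylpropenylamine converts it under neutral conditions into the acid chloride methyl (R)-2-(chlorocarbonyl)-2,5-dimethylhex-4-enoate F4. Magnesium-mediated soft enolisation (MgCl2, pyridine, CH2Cl2) C-acylates the central carbon of 5 to give the triacylmethane methyl (S)-4-acetyl-2-methyl-2-(3-methylbut-2-en-1-yl)-3,5-dioxodecanoate F5. LDA (3 equiv, THF, −78 → 0 °C) then closes the ring by Dieckmann attack of the acetyl CH3 enolate on the ester. Here the acid-derived carbon ends next to the acyl-bearing carbon, so the antipodal half ester gives the same (R)-8.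

Step 5. The second free position of 10 can be alkylated again, and retro-Mannich exchange can give homodimers. The fallback reverses the polarity; it sets out from 10 and comes back at 13. Eschenmoser's salt aminomethylates 10 to the aryl Mannich base 1-{3-[(dimethylamino)methyl]-2,6-dihydroxy-4-methoxyphenyl}butan-1-one F6. MeI gives the trimethylammonium iodide F7. With NaHCO3 in MeCN at rt this loses trimethylamine to give the o-quinone methide 2-butanoyl-3-hydroxy-5-methoxy-6-methylidenecyclohexa-2,4-dien-1-one F8, which is trapped by the acidic C6–H of 8 to give 13.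

**Further compounds**
F1 | step 2 | rac-2-(methoxycarbonyl)-2,5-dimethylhex-4-enoic acid | COC(=O)C(C)(CC=C(C)C)C(=O)O
F2 | step 2 | 1-phenylethylammonium (R)-2-(methoxycarbonyl)-2,5-dimethylhex-4-enoate (one amine enantiomer, its stereochemistry not shown) | COC(=O)[C@](C)(CC=C(C)C)C(=O)[O-].CC([NH3+])c1ccccc1
F3 | step 3 | (S)-2-(methoxycarbonyl)-2,5-dimethylhex-4-enoic acid | COC(=O)[C@@](C)(CC=C(C)C)C(=O)O
F4 | step 3 | methyl (R)-2-(chlorocarbonyl)-2,5-dimethylhex-4-enoate | COC(=O)[C@@](C)(CC=C(C)C)C(Cl)=O
F5 | step 3 | methyl (S)-4-acetyl-2-methyl-2-(3-methylbut-2-en-1-yl)-3,5-dioxodecanoate | COC(=O)[C@@](C)(CC=C(C)C)C(=O)C(C(C)=O)C(=O)CCCCC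
F6 | step 5 | 1-{3-[(dimethylamino)methyl]-2,6-dihydroxy-4-methoxyphenyl}butan-1-one | CCCC(=O)c1c(O)cc(OC)c(CN(C)C)c1O
F7 | step 5 | [(3-butanoyl-2,4-dihydroxy-6-methoxyphenyl)methyl]trimethylammonium iodide | CCCC(=O)c1c(O)cc(OC)c(C[N+](C)(C)C)c1O.[I-]
F8 | step 5 | 2-butanoyl-3-hydroxy-5-methoxy-6-methylidenecyclohexa-2,4-dien-1-one | CCCC(=O)C1=C(O)C=C(OC)C(=C)C1=O
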